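## Retrosynthetic overview
1. C3–Br is made last, by electrophilic bromination of 5,6-dibromoindole 6 at its most nucleophilic carbon.
2. The C3–H of 6 comes from C3–CO2Me. The ester in 4 is a removable blocking and deactivating group, taken off by saponification and protodecarboxylation.
3. C5–Br and C6–Br come from a double electrophilic bromination of methyl indole-3-carboxylate 1.
4. No ring is formed, because the indole bicycle is bought intact in 1.

Assumption: the target is planar and has no stereocentre, so "single enantiomer" does not apply. 5,6-Dibromoindole is treated as a speciality intermediate to be made from the bulk chemical 1, not bought.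

## Route

Step 1
Reactants: 1 methyl 1H-indole-3-carboxylate
Product: 4 methyl 5,6-dibromo-1H-indole-3-carboxylate, via methyl 6-bromo-1H-indole-3-carboxylate 2 (not isolated), via methyl 5-bromo-1H-indole-3-carboxylate 3 (not isolated)
Conditions: Br2 (2.3 equiv), AcOH, rt, 48 h; filter the precipitate
Reagents that add atoms: bromine, BrBr
Why: In this electrophilic aromatic substitution the ester blocks C3 and deactivates C2 as a vinylogous carbamate, so Br2 attacks the unhindered activated positions C5 (para to N1) and C6 (para to C3a), and both monobromides 2 and 3 converge on the same dibromide; no stereocentre is formed.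

Step 2
Reactants: 4 methyl 5,6-dibromo-1H-indole-3-carboxylate
Product: 6 5,6-dibromo-1H-indole, via 5,6-dibromo-1H-indole-3-carboxylic acid 5 (not isolated)
Conditions: NaOH (aq, 3 equiv), MeOH, sealed tube/µW, 150 °C; then aq HCl to pH 6
Reagents that add atoms: none
Why: Saponification gives 5 as its salt, which undergoes protodecarboxylation by C3 protonation to a 3H-indole and loss of CO2, while the unactivated aryl bromides are inert to hydroxide; no stereocentre is formed.

Step 3
Reactants: 6 5,6-dibromo-1H-indole
Product: 7 3,5,6-tribromo-1H-indole
Conditions: NBS (1.0 equiv), DMF, 0 °C, dark, 1 h; pour into ice-water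
Reagents that add atoms: N-bromosuccinimide, O=C1CCC(=O)N1Br
Why: Electrophilic aromatic substitution occurs at C3, the enamine β-carbon of an N–H indole, and one equivalent of NBS at low temperature on this bromine-deactivated ring stops before C2 is attacked; the product is achiral.

## Compound list
1 | methyl 1H-indole-3-carboxylate | COC(=O)c1c[nH]c2ccccc12 | starting material
2 | methyl 6-bromo-1H-indole-3-carboxylate | COC(=O)c1c[nH]c2cc(Br)ccc12 | intermediate (not isolated)
3 | methyl 5-bromo-1H-indole-3-carboxylate | COC(=O)c1c[nH]c2ccc(Br)cc12 | intermediate (not isolated)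
4 | methyl 5,6-dibromo-1H-indole-3-carboxylate | COC(=O)c1c[nH]c2cc(Br)c(Br)cc12 | intermediate
5 | 5,6-dibromo-1H-indole-3-carboxylic acid | OC(=O)c1c[nH]c2cc(Br)c(Br)cc12 | intermediate (not isolated)
6 | 5,6-dibromo-1H-indole | Brc1cc2cc[nH]c2cc1Br | intermediate
7 | 3,5,6-tribromo-1H-indole | Brc1cc2[nH]cc(Br)c2cc1Br | target

Total step count: 3. Longest linear sequence: 3.

## Steps most likely to fail, with fallbacks

**Step 1.** The risks are incomplete convergence of 2 and 3, stray C2, C4 or C7 bromination, and isomers that are hard to separate. The fallback gives up substitution on the intact indole and builds the pyrrole ring onto a benzene that already carries both bromines. It sets out at the level of 1, which it replaces by purchased 3,4-dibromoaniline F1, and comes back to the route at 6.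
- NIS in MeCN/AcOH iodinates F1 at its only unhindered ortho position, giving 4,5-dibromo-2-iodoaniline F2.
- Sonogashira coupling with trimethylsilylacetylene (PdCl2(PPh3)2, CuI, Et3N, rt) reacts only at C–I and gives 4,5-dibromo-2-[(trimethylsilyl)ethynyl]aniline F3.
- Catalytic K2CO3 in MeOH desilylates F3 to 4,5-dibromo-2-ethynylaniline F4.
- CuI in DMF at 100 °C closes the ring by 5-endo-dig hydroamination to 6.

**Step 2.** The vinylogous-carbamate ester may resist hydrolysis, the electron-poor acid may decarboxylate slowly, and material may decompose at 150 °C. The fallback never makes 6. It sets out from 4 and comes back at 7.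
- 4 is saponified with KOH in refluxing aqueous EtOH, and acid 5 is isolated by acidification and filtration.
- 5 is treated with NBS (1.05 equiv) in DMF at 0 °C to rt.
- Ipso attack of Br+ at C3 followed by loss of CO2 (ionic halodecarboxylation) puts the bromine where the carboxyl group stood.
- This fallback makes no compound outside the compound list (F0).

**Step 3.** N–H 3-bromoindoles are sensitive to acid and light. Other risks are C2 over-bromination to the tetrabromide and oxidation to the oxindole on work-up. The fallback is a protecting-group detour that sets out from 6 and comes back at 7.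
- 6 is silylated with NaH and TBSCl in THF at 0 °C, giving 5,6-dibromo-1-(tert-butyldimethylsilyl)-1H-indole F5. No alkyllithium is used because of the aryl bromides.
- NBS in THF at −78 °C gives 3,5,6-tribromo-1-(tert-butyldimethylsilyl)-1H-indole F6. This compound is stable and can be chromatographed, and its bulky silyl group shields C2.
- TBAF in THF at 0 °C releases 7 under non-acidic, non-oxidising conditions.

## Further compounds
F1 | step 1 | 3,4-dibromoaniline (purchased) | Nc1ccc(Br)c(Br)c1
F2 | step 1 | 4,5-dibromo-2-iodoaniline | Nc1cc(Br)c(Br)cc1I
F3 | step 1 | 4,5-dibromo-2-[(trimethylsilyl)ethynyl]aniline | Nc1cc(Br)c(Br)cc1C#C[Si](C)(C)C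
F4 | step 1 | 4,5-dibromo-2-ethynylaniline | Nc1cc(Br)c(Br)cc1C#C
F0 | step 2 | none | none
F5 | step 3 | 5,6-dibromo-1-(tert-butyldimethylsilyl)-1H-indole | CC(C)(C)[Si](C)(C)n1ccc2cc(Br)c(Br)cc12
F6 | step 3 | 3,5,6-tribromo-1-(tert-butyldimethylsilyl)-1H-indole | CC(C)(C)[Si](C)(C)n1cc(Br)c2cc(Br)c(Br)cc12
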